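## Retrosynthetic overview
1. Target ⇒ break the benzylic C1'–O(acyl) bond last. The precursors are the 8-(3-methyl-2-oxobut-3-enyl)coumarin ketone and isovaleric acid, joined by a catalytic enantioselective oxidative α-acyloxylation that sets the only stereocentre, (R).
2. Ketone ⇒ break C8–C1'. The precursors are 8-iodo-6,7-dimethoxycoumarin and the silyl dienol ether of 3-methylbut-3-en-2-one, joined by a base-free Pd α-arylation.
3. Iodide ⇒ scopoletin, by C8 iodination and then O-methylation.
4. Rings: none is formed. The benzopyranone bicycle is bought intact in scopoletin.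

Assumption: the stereocentre in the SMILES is (R) (O > C=O > aryl > H). The sense of induction of the new catalytic step must be calibrated once; both catalyst antipodes are accessible, and the route is written for the antipode that gives (R).

## Route

Step 1
Reactants: 1 scopoletin (7-hydroxy-6-methoxy-2H-chromen-2-one)
Product: 2 7-hydroxy-8-iodo-6-methoxy-2H-chromen-2-one
Conditions: I2 (1.05 equiv), KI, 25% aq NH3, 0 °C to rt; then dil. H2SO4, filter
Reagents that add atoms: iodine, SMILES II
Why: Electrophilic aromatic iodination of the phenoxide, in which C8 is the only open position ortho or para to the 7-O− because C6 carries OMe and the para position is the ring fusion.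

Step 2
Reactants: 2 7-hydroxy-8-iodo-6-methoxy-2H-chromen-2-one
Product: 3 8-iodo-6,7-dimethoxy-2H-chromen-2-one
Conditions: MeI (1.5 equiv), K2CO3 (2 equiv), acetone, reflux
Reagents that add atoms: iodomethane, SMILES CI
Why: Williamson ether synthesis on the acidic phenol, under conditions that leave the lactone and the aryl iodide untouched.

Step 3
Reactants: 4 3-methylbut-3-en-2-one
Product: 5 trimethyl[(3-methylbuta-1,3-dien-2-yl)oxy]silane
Conditions: TMSOTf (1.1 equiv), Et3N (1.3 equiv), Et2O, 0 °C; pentane extraction, distil under reduced pressure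
Reagents that add atoms: trimethylsilyl trifluoromethanesulfonate, SMILES C[Si](C)(C)OS(=O)(=O)C(F)(F)F
Why: Soft enolisation (silyl enol ether formation), in which the silyl triflate activates the carbonyl and Et3N removes a proton from the only enolisable carbon, the methyl group, to give the cross-conjugated 2-silyloxydiene.

Step 4
Reactants: 3 8-iodo-6,7-dimethoxy-2H-chromen-2-one; 5 trimethyl[(3-methylbuta-1,3-dien-2-yl)oxy]silane (1.5 equiv)
Product: 7 6,7-dimethoxy-8-(3-methyl-2-oxobut-3-en-1-yl)-2H-chromen-2-one, via tributyltin dienolate 6 (not isolated)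
Conditions: Pd2(dba)3 (2.5 mol %), P(t-Bu)3 (6 mol %), Bu3SnF (1.3 equiv), BHT (1 mol %), PhMe, 85 °C; aq KF work-up
Reagents that add atoms: none
Why: Base-free Pd-catalysed α-arylation of a silyl enol ether through its tin enolate (Kuwajima–Urabe/Migita type), in which the cross-conjugated dienolate has a single nucleophilic carbon, the neutral medium spares lactone and enone, and the di-ortho-substituted aryl group blocks a second arylation.

Step 5
Reactants: 7 6,7-dimethoxy-8-(3-methyl-2-oxobut-3-en-1-yl)-2H-chromen-2-one; 8 isovaleric acid (3-methylbutanoic acid, 2 equiv)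
Product: 10 (1R)-1-(6,7-dimethoxy-2-oxo-2H-chromen-8-yl)-3-methyl-2-oxobut-3-en-1-yl 3-methylbutanoate (CNP0283239.1), via racemic alpha-iodoketone 9 (not isolated)
Conditions: C2-symmetric N-spiro bis(binaphthyl)ammonium iodide with 3,3'-bis[3,5-bis(trifluoromethyl)phenyl] arms (10 mol %), t-BuOOH (5.5 M in decane, 1.5 equiv, slow addition), MTBE, 25 °C, dark; aq Na2S2O3 quench, neutral silica
Reagents that add atoms: none
Why: Proposed new method: an enantioconvergent intermolecular hypoiodite-catalysed oxidative α-acyloxylation in which t-BuOOH oxidises the iodide of the chiral ammonium salt to hypoiodite, this iodinates the only enolisable carbon of 7 to give benzylic α-iodoketone 9 whose enantiomers interconvert quickly by degenerate iodide exchange and enolisation, and the tight chiral ammonium isovalerate ion pair displaces iodide from the matched (S)-9 by SN2 inversion to form the C1'–O bond as the (R)-ester and return the iodide catalyst, while the excess acid and the twisted di-ortho-substituted aryl group keep the product from enolising; the closest known reaction types are the achiral Bu4NI/t-BuOOH α-oxyacylation of ketones with carboxylic acids and the chiral ammonium hypoiodite oxidative cycloetherification and α-azidation of carbonyl compounds, which to my knowledge have not been extended to an intermolecular enantioselective coupling of a simple ketone with an aliphatic acid.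

## Compound list
1 | scopoletin (7-hydroxy-6-methoxy-2H-chromen-2-one) | COc1cc2ccc(=O)oc2cc1O | starting material
2 | 7-hydroxy-8-iodo-6-methoxy-2H-chromen-2-one | COc1cc2ccc(=O)oc2c(I)c1O | intermediate
3 | 8-iodo-6,7-dimethoxy-2H-chromen-2-one | COc1cc2ccc(=O)oc2c(I)c1OC | intermediate
4 | 3-methylbut-3-en-2-one | CC(=O)C(C)=C | starting material
5 | trimethyl[(3-methylbuta-1,3-dien-2-yl)oxy]silane | C=C(C)C(=C)O[Si](C)(C)C | intermediate
6 | tributyl[(3-methylbuta-1,3-dien-2-yl)oxy]stannane (not isolated) | C=C(C)C(=C)O[Sn](CCCC)(CCCC)CCCC | intermediate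
7 | 6,7-dimethoxy-8-(3-methyl-2-oxobut-3-en-1-yl)-2H-chromen-2-one | C=C(C)C(=O)Cc1c(OC)c(OC)cc2ccc(=O)oc12 | intermediate
8 | isovaleric acid (3-methylbutanoic acid) | CC(C)CC(=O)O | starting material
9 | 8-(1-iodo-3-methyl-2-oxobut-3-en-1-yl)-6,7-dimethoxy-2H-chromen-2-one (racemic, not isolated) | C=C(C)C(=O)C(I)c1c(OC)c(OC)cc2ccc(=O)oc12 | intermediate
10 | (1R)-1-(6,7-dimethoxy-2-oxo-2H-chromen-8-yl)-3-methyl-2-oxobut-3-en-1-yl 3-methylbutanoate | C=C(C)C(=O)[C@H](OC(=O)CC(C)C)c1c(OC)c(OC)cc2ccc(=O)oc12 | target

## Step count
- Total steps: 5.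
- Longest linear sequence: 4 (steps 1, 2, 4, 5).

## Steps most likely to fail

**Step 5 (the proposed new step).**
- Risks: low ee from an achiral iodine background reaction or from slow racemisation of 9, slow erosion of ee in the product, iodination at C5, and over-oxidation.
- The fallback uses known chemistry. It sets out from 7 and comes back at 10.
- Regitz diazo transfer (4-acetamidobenzenesulfonyl azide, DBU, MeCN, 0 °C to rt) gives 8-(1-diazo-3-methyl-2-oxobut-3-en-1-yl)-6,7-dimethoxy-2H-chromen-2-one F1.
- F1 then undergoes the established asymmetric carbene O–H insertion of a carboxylic acid into an α-aryl-α-diazoketone with 8. The catalyst pair is Rh2(TPA)4 with a chiral spiro phosphoric acid as proton shuttle, in CH2Cl2. This gives 10 at the cost of one extra step.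

**Step 4.**
- Risks: sluggish coupling at the di-ortho-substituted iodide, Heck arylation of the diene or enone terminus, protodeiodination, and polymerisation.
- The fallback sets out from 3 and comes back at 7.
- Linear-selective Suzuki–Miyaura coupling with 3-methylbut-2-enylboronic acid pinacol ester (Pd(OAc)2, bulky dialkylbiarylphosphine, aq K3PO4, THF, 40 °C) gives 6,7-dimethoxy-8-(3-methylbut-2-en-1-yl)-2H-chromen-2-one F2.
- Schenck ene reaction with singlet oxygen (O2, TPP, hν, CH2Cl2) gives 8-(2-hydroperoxy-3-methylbut-3-en-1-yl)-6,7-dimethoxy-2H-chromen-2-one F3.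
- F3 is dehydrated in the same pot (Ac2O, pyridine, DMAP; Kornblum–DeLaMare type) to 7. The tertiary regioisomer is removed by chromatography.

**Step 1.**
- Risks: over-iodination and partial lactone opening in aqueous ammonia.
- The fallback avoids halogenation and cross-coupling altogether. It sets out from 1 and comes back at 7, bypassing steps 2–4.
- O-alkylation with 3-chloro-3-methylbut-1-yne (K2CO3, KI, acetone, reflux) gives 6-methoxy-7-[(2-methylbut-3-yn-2-yl)oxy]-2H-chromen-2-one F4.
- Lindlar semihydrogenation gives 6-methoxy-7-[(2-methylbut-3-en-2-yl)oxy]-2H-chromen-2-one F5.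
- Aromatic Claisen rearrangement (N,N-diethylaniline, 130–150 °C) can only go to C8 and gives cedrelopsin, 7-hydroxy-6-methoxy-8-(3-methylbut-2-en-1-yl)-2H-chromen-2-one F6.
- MeI/K2CO3 converts F6 into 6,7-dimethoxy-8-(3-methylbut-2-en-1-yl)-2H-chromen-2-one F2. Photooxygenation to the hydroperoxide 8-(2-hydroperoxy-3-methylbut-3-en-1-yl)-6,7-dimethoxy-2H-chromen-2-one F3 and dehydration, as above, then give 7.

## Further compounds
F1 | step 5 | 8-(1-diazo-3-methyl-2-oxobut-3-en-1-yl)-6,7-dimethoxy-2H-chromen-2-one | COc1cc2ccc(=O)oc2c(C(=[N+]=[N-])C(=O)C(C)=C)c1OC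
F2 | step 4 | 6,7-dimethoxy-8-(3-methylbut-2-en-1-yl)-2H-chromen-2-one | COc1cc2ccc(=O)oc2c(CC=C(C)C)c1OC
F3 | step 4 | 8-(2-hydroperoxy-3-methylbut-3-en-1-yl)-6,7-dimethoxy-2H-chromen-2-one (racemic) | COc1cc2ccc(=O)oc2c(CC(OO)C(C)=C)c1OC
F4 | step 1 | 6-methoxy-7-[(2-methylbut-3-yn-2-yl)oxy]-2H-chromen-2-one | COc1cc2ccc(=O)oc2cc1OC(C)(C)C#C
F5 | step 1 | 6-methoxy-7-[(2-methylbut-3-en-2-yl)oxy]-2H-chromen-2-one | COc1cc2ccc(=O)oc2cc1OC(C)(C)C=C
F6 | step 1 | cedrelopsin, 7-hydroxy-6-methoxy-8-(3-methylbut-2-en-1-yl)-2H-chromen-2-one | COc1cc2ccc(=O)oc2c(CC=C(C)C)c1O
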